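**Assumption:** the target SMILES has no stereocentre and no stereogenic double bond (colupulone is achiral, drawn as one enol tautomer), so "single enantiomer" needs no stereocontrol.

**Retrosynthetic overview**
- No ring is formed: the six-membered carbocycle comes intact from phloroglucinol and is dearomatised in the last step.
- Disconnect the three C-prenyl bonds, including the gem-diprenyl quaternary carbon, to phlorisobutyrophenone and three prenyl bromide (one-pot triple C-alkylation).
- Disconnect the aryl–acyl bond to phloroglucinol and isobutyryl chloride (Friedel–Crafts acylation).

**Route**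

Step 1
Reactants: 1 phloroglucinol (benzene-1,3,5-triol, anhydrous); 2 isobutyryl chloride (2-methylpropanoyl chloride)
Product: 3 phlorisobutyrophenone (2-methyl-1-(2,4,6-trihydroxyphenyl)propan-1-one)
Conditions: AlCl3 (4 equiv), PhNO2/CH2Cl2, 0 °C → 45 °C; then ice/1 M HCl
Reagents that add atoms: 2 isobutyryl chloride, CC(C)C(Cl)=O
Why: Friedel–Crafts C-acylation, in which the acylium ion attacks the very electron-rich ring and the chelated aryl ketone formed is deactivated towards a second acylation; no stereocentre is formed.

Step 2
Reactants: 3 phlorisobutyrophenone; 4 prenyl bromide (1-bromo-3-methylbut-2-ene, 3.0 equiv)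
Product: 7 colupulone, via 3-prenylphlorisobutyrophenone 5 (not isolated), via deoxycohumulone 6 (not isolated)
Conditions: liq. NH3/Et2O, −40 °C, N2; evaporate NH3, cold 1 M HCl; crystallise from hexane
Reagents that add atoms: 4 prenyl bromide, CC(C)=CCBr
Why: Three successive SN2 C-alkylations of the ambident phloroglucinolate (ammonium salt) by the soft allylic bromide, the third at an already prenylated carbon in a dearomatising alkylation that gives the gem-diprenyl quaternary carbon; that carbon carries two identical prenyl groups, so no stereocentre arises.

**Compound list**
1 | phloroglucinol (benzene-1,3,5-triol) | Oc1cc(O)cc(O)c1 | starting material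
2 | isobutyryl chloride (2-methylpropanoyl chloride) | CC(C)C(Cl)=O | starting material
3 | phlorisobutyrophenone, 2-methyl-1-(2,4,6-trihydroxyphenyl)propan-1-one | CC(C)C(=O)c1c(O)cc(O)cc1O | intermediate
4 | prenyl bromide (1-bromo-3-methylbut-2-ene) | CC(C)=CCBr | starting material
5 | 3-prenylphlorisobutyrophenone, 2-methyl-1-[2,4,6-trihydroxy-3-(3-methylbut-2-en-1-yl)phenyl]propan-1-one | CC(C)=CCc1c(O)cc(O)c(C(=O)C(C)C)c1O | intermediate
6 | deoxycohumulone, 2-methyl-1-[2,4,6-trihydroxy-3,5-bis(3-methylbut-2-en-1-yl)phenyl]propan-1-one | CC(C)=CCc1c(O)c(CC=C(C)C)c(O)c(C(=O)C(C)C)c1O | intermediate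
7 | colupulone, 3,5-dihydroxy-2-(2-methylpropanoyl)-4,6,6-tris(3-methylbut-2-en-1-yl)cyclohexa-2,4-dien-1-one (achiral) | CC(C)=CCC1=C(O)C(CC=C(C)C)(CC=C(C)C)C(=O)C(C(=O)C(C)C)=C1O | target

**Totals**
Total step count: 2. Longest linear sequence: 2 steps (1 → 3 → 7).

**Steps most likely to fail** (the route has only two steps, so both are ranked and there is no third)

Most at risk, step 2 (one-pot triple prenylation). The risks are mixtures of under- and over-prenylated products, O-prenylation, and acid-induced chroman formation or autoxidation of the product. The fallback sets out from 3 and comes back to the route at 7, and splits the prenylations into two mechanistically different stages. First, 3 is C-prenylated twice by electrophilic aromatic substitution with 2-methylbut-3-en-2-ol and substoichiometric BF3·OEt2 in dioxane at room temperature. These acidic conditions generate the prenyl cation and cannot dearomatise, so the sequence stops at the aromatic deoxycohumulone 6 (through 5), which is now isolated and purified. Second, 6 is given exactly one equivalent of prenyl bromide 4 in liquid NH3/Et2O at −40 °C, so that only the single dearomatising alkylation to 7 remains. This fallback makes no compound outside the compound list (F0).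

Second, step 1 (Friedel–Crafts acylation). The risks are O-acylation, diacylation, poor solubility of the phloroglucinol–AlCl3 complex, and tedious removal of nitrobenzene. The fallback sets out from 1 and comes back to the route at 3, and replaces the acid chloride/AlCl3 chemistry by a Houben–Hoesch reaction. Compound 1 is treated with isobutyronitrile and dry HCl gas (catalytic ZnCl2, Et2O, 0 °C), which precipitates the mono-C-acylated 2-methyl-1-(2,4,6-trihydroxyphenyl)propan-1-iminium chloride F1. The iminium salt cannot react a second time. It is filtered and hydrolysed in boiling water to 3.

**Further compounds**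
F0 | step 2 | none | none
F1 | step 1 | 2-methyl-1-(2,4,6-trihydroxyphenyl)propan-1-iminium chloride (Hoesch ketiminium salt) | CC(C)C(=[NH2+])c1c(O)cc(O)cc1O.[Cl-]
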